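Numbering: decalin C1–C10 (C9 carbinol), linker C11–C12, 1,2-dioxane (ring C) carbons C13–C16, acid α-carbon C17. Everything rests on the C12–C13 bond between the linker and the methyl-bearing, fully substituted peroxide carbon of ring C. The key step, a one-pot 9-BBN hydroboration/B-alkyl Suzuki–Miyaura coupling, unites a sclareolide-derived C9 vinyl carbinol with a 2-bromoalkene carrying the C16/C17 stereodiad of an Evans aldol. It exploits C13 as a masked ketone: the coupling delivers it as a 1,1-disubstituted alkene; ozonolysis in methanol, SN2 peroxide closure at C16 and axial methyl delivery to the cyclic peroxycarbenium ion then relay C16 to C13.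

Key step: step 14

Remark on numbering: C8 is the CH(CH3) carbon of ring B, C18 the carboxyl carbon; α is the face opposite to the C10 methyl group; the decalin is ring A/ring B.
Assumption: (+)-sclareolide, 2-bromoprop-2-en-1-ol and (S)-4-benzyl-3-propionyloxazolidin-2-one are taken as commercial.

**Decalin fragment**

Step 1
Reactants: 1 (+)-sclareolide
Product: 3 9(11)-dehydrosclareolide, via 11α-phenylselanyl-sclareolide 2 (not isolated)
Conditions: LiN(iPr)2, THF, −78 °C; PhSeBr; then 30% H2O2, pyridine, CH2Cl2, 0 °C to rt
Reagents that add atoms: none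
Why: α-Selenenylation of the lactone enolate from the α-face (the β-face carries the two axial methyl groups) followed by selenoxide syn-elimination toward H-9, the only β-hydrogen, should give the butenolide with the C9=C11 double bond (Reich–Sharpless selenoxide elimination).

Step 2
Reactants: 3 9(11)-dehydrosclareolide
Product: 4 8α-glyoxyloyloxy-11-nordriman-9-one (8β-methyl)
Conditions: O3, CH2Cl2/MeOH 4:1, −78 °C; Me2S, −78 °C to rt
Reagents that add atoms: ozone ([O-][O+]=O)
Why: Criegee ozonolysis of the only C=C bond should turn C9 into the ring ketone and leave C11–C12 as a glyoxylate ester on the C8 oxygen, which thereby becomes an α-acyloxy group ready for reductive removal.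

Step 3
Reactants: 4 8α-glyoxyloyloxy-11-nordriman-9-one
Product: 5 (2R,4aS,8aS)-2,5,5,8a-tetramethyloctahydronaphthalen-1(2H)-one (8α-methyl-11-nordriman-9-one)
Conditions: SmI2 (excess), THF/MeOH, −78 °C to rt; then NaOMe (cat.), MeOH, rt
Reagents that add atoms: none
Why: Samarium diiodide should reduce the ketone to a ketyl that expels the α-acyloxy group (reductive α-deoxygenation of an α-acyloxy ketone), and methoxide equilibration places the C8 methyl group equatorial (α), away from the axial C10 methyl group (thermodynamic control).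

Step 4
Reactants: 5 8α-methyl-11-nordriman-9-one
Product: 6 (8βH)-drim-9(11)-ene (exocyclic C9=C11H2)
Conditions: Ph3PCH3Br, KOtBu, toluene, 100 °C
Reagents that add atoms: methyltriphenylphosphonium bromide (C[P+](c1ccccc1)(c1ccccc1)c1ccccc1.[Br-])
Why: Wittig methylenation under Conia conditions is the standard answer to hindered α-branched cyclohexanones, and C8 stays equatorial because that ketone epimer is strongly favoured.

Step 5
Reactants: 6 (8βH)-drim-9(11)-ene
Product: 7 9α,11-epoxy-(8βH)-drimane (spiro-epoxide with oxygen α)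
Conditions: mCPBA, NaHCO3, CH2Cl2, 0 °C
Reagents that add atoms: mCPBA (OOC(=O)c1cccc(Cl)c1)
Why: In this Prilezhaev epoxidation the peracid should attack along the axial trajectory on the α-face, because the β-face is shielded by the axial C10 methyl group on the neighbouring carbon, which puts the oxygen α on C9 (substrate control).

Step 6
Reactants: 7 9α,11-epoxy-(8βH)-drimane
Product: 8 (1R,2R,4aS,8aS)-2,5,5,8a-tetramethyl-1-vinyldecahydronaphthalen-1-ol (9α-hydroxy, 9β-vinyl)
Conditions: Me3S+ I−, n-BuLi, THF, −10 °C to rt
Reagents that add atoms: trimethylsulfonium iodide (C[S+](C)C.[I-])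
Why: Dimethylsulfonium methylide should open the epoxide at its CH2 terminus (C11) and the sulfonium betaine then eliminates to the one-carbon-homologated allylic alcohol (ylide homologation of epoxides), the C9–O bond and hence the 9α-oxygen being untouched.

Step 7
Reactants: 8 9α-hydroxy-9β-vinyl decalin
Product: 9 trimethylsilyl ether of 8
Conditions: TMSOTf, 2,6-lutidine, CH2Cl2, −78 to 0 °C
Reagents that add atoms: trimethylsilyl triflate (C[Si](C)(C)OS(=O)(=O)C(F)(F)F)
Why: Silylation with the silyl triflate should cap the hindered tertiary alcohol so that it cannot trap the carbonyl oxide in step 15.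

**Side-chain fragment**

Step 8
Reactants: 10 2-bromoprop-2-en-1-ol
Product: 12 ethyl 4-bromopent-4-enoate, via ketene acetal 11 (not isolated)
Conditions: MeC(OEt)3, EtCO2H (cat.), 140 °C, ethanol distilled off
Reagents that add atoms: triethyl orthoacetate (CCOC(C)(OCC)OCC)
Why: Johnson–Claisen rearrangement, in which the mixed ketene acetal undergoes a [3,3]-sigmatropic shift that attaches the acetate unit to the allyl terminus and regenerates the 2-bromoalkene.

Step 9
Reactants: 12 ethyl 4-bromopent-4-enoate
Product: 13 4-bromopent-4-enal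
Conditions: i-Bu2AlH, CH2Cl2, −78 °C
Reagents that add atoms: none
Why: Partial ester reduction, which stops at the aluminium hemiacetal at low temperature and releases the aldehyde on work-up.

Step 10
Reactants: 13 4-bromopent-4-enal; 14 (S)-4-benzyl-3-propionyloxazolidin-2-one
Product: 16 (S)-4-benzyl-3-[(2S,3R)-6-bromo-3-hydroxy-2-methylhept-6-enoyl]oxazolidin-2-one, via Z-boron enolate 15 (not isolated)
Conditions: Bu2BOTf, i-Pr2NEt, CH2Cl2, 0 °C; 13, −78 to 0 °C; pH 7 buffer, MeOH, H2O2
Reagents that add atoms: none
Why: Evans syn-aldol reaction through a Zimmerman–Traxler chair in which the benzyl group of the auxiliary shields one enolate face, setting C17 (S) and C16 (R) (auxiliary control).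

Step 11
Reactants: 16 syn-aldol imide
Product: 17 (2R,3R)-6-bromo-2-methylhept-6-ene-1,3-diol
Conditions: LiBH4, MeOH (1 equiv), THF, 0 °C
Reagents that add atoms: none
Why: Reductive cleavage of the N-acyl oxazolidinone should give the 1,3-diol and leave the vinyl bromide and both stereocentres untouched.

Step 12
Reactants: 17 diol
Product: 18 (2R,3R)-6-bromo-1-(tert-butyldimethylsilyloxy)-2-methylhept-6-en-3-ol
Conditions: TBSCl, imidazole, CH2Cl2, 0 °C
Reagents that add atoms: tert-butyldimethylsilyl chloride (CC(C)(C)[Si](C)(C)Cl)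
Why: Silylation should be selective for the primary hydroxyl group on steric grounds.

Step 13
Reactants: 18 primary TBS ether
Product: 19 (2R,3R)-6-bromo-1-(tert-butyldimethylsilyloxy)-2-methylhept-6-en-3-yl methanesulfonate
Conditions: MsCl, Et3N, CH2Cl2, 0 °C
Reagents that add atoms: methanesulfonyl chloride (CS(=O)(=O)Cl)
Why: Mesylation (retention at C16) installs the leaving group that the peroxide anion displaces with inversion in step 16.

**Union and completion**

Step 14
Reactants: 9 TMS-protected C9 vinyl carbinol; 19 bromoalkene mesylate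
Product: 21 (2R,3R)-1-(tert-butyldimethylsilyloxy)-2-methyl-6-methylidene-8-[(1R,2R,4aS,8aS)-2,5,5,8a-tetramethyl-1-(trimethylsilyloxy)decahydronaphthalen-1-yl]octan-3-yl methanesulfonate, via B-alkyl-9-BBN 20 (not isolated)
Conditions: 9-BBN, THF, 0 to 50 °C; then 19, PdCl2(dppf) (cat.), AsPh3, Cs2CO3, DMF/H2O, rt
Reagents that add atoms: none
Why: 9-BBN adds anti-Markovnikov to the vinyl group of 9 and places boron on C12; zerovalent palladium inserts into the C13–Br bond of 19, the primary alkyl group is transferred from the hydroxide-activated borane to divalent palladium, and reductive elimination forms the C12–C13 sp3–sp2 bond. The closest known reaction type is the B-alkyl Suzuki–Miyaura fragment coupling of a B-alkyl-9-BBN with a 2-bromo-1-alkene. No ring is closed and no stereocentre is formed; the step is made at the alkene oxidation level on purpose, because a C12 nucleophile added to a methyl-bearing cyclic peroxycarbenium ion would enter axially and give the C13 epimer, whereas a masked C13 ketone lets the methyl group enter last. Regioselective hydroboration is needed and is secured by the fully substituted C9 next to the alkene and by the bulk of 9-BBN. Chemoselective oxidative addition is needed and is secured by the far higher reactivity of the alkenyl C–Br bond compared with the secondary mesylate and the silyl ethers. Transfer of the primary alkyl group is favoured over the secondary B–C bonds of the bicycle.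

Step 15
Reactants: 21 C13-methylidene coupling product
Product: 22 C13 α-methoxy hydroperoxide of 21 (6-hydroperoxy-6-methoxy in place of 6-methylidene; both C13 epimers)
Conditions: O3, CH2Cl2/MeOH 4:1, −78 °C; N2 purge, concentration without reductant
Reagents that add atoms: ozone ([O-][O+]=O); methanol (CO)
Why: Criegee ozonolysis of a 1,1-disubstituted alkene should split off formaldehyde and give the more substituted carbonyl oxide at C13, which methanol traps as the hydroperoxy ketal; the configuration at C13 is of no consequence because it is erased in step 17.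

Step 16
Reactants: 22 hydroperoxy ketal mesylate
Product: 23 (16S,17R)-13-methoxy-1,2-dioxane: ring C closed between the C13 peroxide oxygen and C16 (both C13 epimers)
Conditions: KOtBu, 18-crown-6, THF, 0 °C
Reagents that add atoms: none
Why: Intramolecular SN2 alkylation of the peroxide anion (6-exo-tet) should displace the mesylate with inversion, which closes ring C and sets C16 (S).

Step 17
Reactants: 23 13-methoxy-1,2-dioxane
Product: 25 (13S,16S,17R)-13-methyl-1,2-dioxane bis-silyl ether, via peroxycarbenium ion 24 (not isolated)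
Conditions: AlMe3 (4 equiv), CH2Cl2, −78 to −20 °C
Reagents that add atoms: trimethylaluminium (C[Al](C)C)
Why: Proposed new method: AlMe3 should coordinate the methoxy oxygen of either ketal epimer and ionise it to the cyclic peroxycarbenium ion 24 (the ring O–O oxygen is the poorer Lewis base and its lone pair stabilises the cation), after which a methyl group is transferred from aluminium to C13; the closest known reaction types are the Lewis-acid-mediated substitution of 3-alkoxy-1,2-dioxanes by allylsilanes and silyl enol ethers through peroxycarbenium ions and the C-methylation of ketals by AlMe3; the half-chair cation holds the C16 side chain pseudo-equatorial and the small nucleophile enters along the axial trajectory that leads directly to the chair, so the methyl group should end up axial and cis to the C16 substituent, which is the (13S) configuration (stereoelectronic substrate control from C16).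

Step 18
Reactants: 25 bis-silyl ether
Product: 26 (2R)-2-[(3S,6S)-6-{2-[(1R,2R,4aS,8aS)-1-hydroxy-2,5,5,8a-tetramethyldecahydronaphthalen-1-yl]ethyl}-6-methyl-1,2-dioxan-3-yl]propan-1-ol
Conditions: HF·pyridine, pyridine/THF, 0 °C to rt
Reagents that add atoms: none
Why: Fluoride-mediated desilylation under buffered, non-basic conditions should remove both silyl ethers and spare the dialkyl peroxide.

Step 19
Reactants: 26 diol
Product: 27 (2S)-2-[(3S,6S)-6-{2-[(1R,2R,4aS,8aS)-1-hydroxy-2,5,5,8a-tetramethyldecahydronaphthalen-1-yl]ethyl}-6-methyl-1,2-dioxan-3-yl]propanoic acid (target)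
Conditions: TEMPO (cat.), PhI(OAc)2, MeCN/H2O, rt
Reagents that add atoms: water (O)
Why: Oxoammonium-mediated oxidation of the primary alcohol through the aldehyde hydrate to the acid runs near neutral pH, which should spare the tertiary alcohol, the peroxide and the C17 stereocentre.

**Compound list**

1 | (+)-sclareolide | CC1(C)CCC[C@@]2(C)[C@H]1CC[C@@]1(C)OC(=O)C[C@@H]12 | starting material
2 | 11α-phenylselanyl-sclareolide | CC1(C)CCC[C@@]2(C)[C@H]1CC[C@@]1(C)OC(=O)[C@@H]([Se]c3ccccc3)[C@@H]12 | intermediate (not isolated)
3 | 9(11)-dehydrosclareolide | CC1(C)CCC[C@@]2(C)[C@H]1CC[C@@]1(C)OC(=O)C=C12 | intermediate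
4 | 8α-glyoxyloyloxy-11-nordriman-9-one | CC1(C)CCC[C@@]2(C)[C@H]1CC[C@@](C)(OC(=O)C=O)C2=O | intermediate
5 | (2R,4aS,8aS)-2,5,5,8a-tetramethyloctahydronaphthalen-1(2H)-one | CC1(C)CCC[C@@]2(C)[C@H]1CC[C@@H](C)C2=O | intermediate
6 | (8βH)-drim-9(11)-ene | CC1(C)CCC[C@@]2(C)[C@H]1CC[C@@H](C)C2=C | intermediate
7 | 9α,11-epoxy-(8βH)-drimane | CC1(C)CCC[C@@]2(C)[C@H]1CC[C@@H](C)[C@]21CO1 | intermediate
8 | (1R,2R,4aS,8aS)-2,5,5,8a-tetramethyl-1-vinyldecahydronaphthalen-1-ol | CC1(C)CCC[C@@]2(C)[C@H]1CC[C@@H](C)[C@]2(O)C=C | intermediate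
9 | trimethylsilyl ether of 8 | CC1(C)CCC[C@@]2(C)[C@H]1CC[C@@H](C)[C@]2(O[Si](C)(C)C)C=C | intermediate
10 | 2-bromoprop-2-en-1-ol | OCC(Br)=C | starting material
11 | 2-bromoallyl ethyl ketene acetal | C=C(OCC)OCC(Br)=C | intermediate (not isolated)
12 | ethyl 4-bromopent-4-enoate | CCOC(=O)CCC(Br)=C | intermediate
13 | 4-bromopent-4-enal | O=CCCC(Br)=C | intermediate
14 | (S)-4-benzyl-3-propionyloxazolidin-2-one | CCC(=O)N1[C@@H](Cc2ccccc2)COC1=O | starting material
15 | Z-dibutylboron enolate of 14 | C/C=C(\OB(CCCC)CCCC)N1[C@@H](Cc2ccccc2)COC1=O | intermediate (not isolated)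
16 | (S)-4-benzyl-3-[(2S,3R)-6-bromo-3-hydroxy-2-methylhept-6-enoyl]oxazolidin-2-one | C=C(Br)CC[C@@H](O)[C@H](C)C(=O)N1[C@@H](Cc2ccccc2)COC1=O | intermediate
17 | (2R,3R)-6-bromo-2-methylhept-6-ene-1,3-diol | C=C(Br)CC[C@@H](O)[C@H](C)CO | intermediate
18 | (2R,3R)-6-bromo-1-(tert-butyldimethylsilyloxy)-2-methylhept-6-en-3-ol | C=C(Br)CC[C@@H](O)[C@H](C)CO[Si](C)(C)C(C)(C)C | intermediate
19 | (2R,3R)-6-bromo-1-(tert-butyldimethylsilyloxy)-2-methylhept-6-en-3-yl methanesulfonate | C=C(Br)CC[C@@H](OS(C)(=O)=O)[C@H](C)CO[Si](C)(C)C(C)(C)C | intermediate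
20 | B-alkyl-9-BBN from 9 (boron on C12) | CC1(C)CCC[C@@]2(C)[C@H]1CC[C@@H](C)[C@]2(O[Si](C)(C)C)CCB1C2CCCC1CCC2 | intermediate (not isolated)
21 | C13-methylidene coupling product (16R,17R; C16 mesylate, C18 TBS ether, C9 TMS ether) | CC1(C)CCC[C@@]2(C)[C@H]1CC[C@@H](C)[C@]2(O[Si](C)(C)C)CCC(=C)CC[C@@H](OS(C)(=O)=O)[C@H](C)CO[Si](C)(C)C(C)(C)C | intermediate
22 | C13 α-methoxy hydroperoxide (both C13 epimers) | CC1(C)CCC[C@@]2(C)[C@H]1CC[C@@H](C)[C@]2(O[Si](C)(C)C)CCC(OC)(OO)CC[C@@H](OS(C)(=O)=O)[C@H](C)CO[Si](C)(C)C(C)(C)C | intermediate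
23 | (16S,17R)-13-methoxy-1,2-dioxane (both C13 epimers) | CC1(C)CCC[C@@]2(C)[C@H]1CC[C@@H](C)[C@]2(O[Si](C)(C)C)CCC1(OC)CC[C@@H]([C@H](C)CO[Si](C)(C)C(C)(C)C)OO1 | intermediate
24 | cyclic peroxycarbenium ion (C13=O+) | CC1(C)CCC[C@@]2(C)[C@H]1CC[C@@H](C)[C@]2(O[Si](C)(C)C)CCC1=[O+]O[C@@H](CC1)[C@H](C)CO[Si](C)(C)C(C)(C)C | intermediate (not isolated)
25 | (13S,16S,17R)-13-methyl-1,2-dioxane bis-silyl ether | CC1(C)CCC[C@@]2(C)[C@H]1CC[C@@H](C)[C@]2(O[Si](C)(C)C)CC[C@]1(C)CC[C@@H]([C@H](C)CO[Si](C)(C)C(C)(C)C)OO1 | intermediate
26 | (2R)-2-[(3S,6S)-6-{2-[(1R,2R,4aS,8aS)-1-hydroxy-2,5,5,8a-tetramethyldecahydronaphthalen-1-yl]ethyl}-6-methyl-1,2-dioxan-3-yl]propan-1-ol | CC1(C)CCC[C@@]2(C)[C@H]1CC[C@@H](C)[C@]2(O)CC[C@]1(C)CC[C@@H]([C@H](C)CO)OO1 | intermediate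
27 | (2S)-2-[(3S,6S)-6-{2-[(1R,2R,4aS,8aS)-1-hydroxy-2,5,5,8a-tetramethyldecahydronaphthalen-1-yl]ethyl}-6-methyl-1,2-dioxan-3-yl]propanoic acid | CC1(C)CCC[C@@]2(C)[C@H]1CC[C@@H](C)[C@]2(O)CC[C@]1(C)CC[C@@H]([C@H](C)C(=O)O)OO1 | target

**Count and risks**

Total step count: 19. Longest linear sequence: 13 steps (steps 1–7 and 14–19).

Steps most likely to fail:

1. Step 17 (Proposed new method). Methyl transfer may go to a peroxide oxygen, or the Lewis acid may trigger O–O heterolysis or ionise the ring C–O bond instead of the methoxy group. Facial selectivity could also erode if methyl is delivered inside a contact ion pair from an equatorial methoxy epimer. Reversible capture of the cation by the C9 silyl ether oxygen would be harmless, since it re-ionises and the silyl groups are removed in step 18. Fallback with known chemistry, setting out from 21 and returning at 25: cobalt-catalysed Isayama–Mukaiyama hydroperoxysilylation of the 1,1-disubstituted alkene (Co(acac)2 with divalent cobalt, O2, Et3SiH, 1,2-dichloroethane, rt) makes the C13 methyl group by hydrogen-atom transfer and traps the tertiary radical with O2, giving the tertiary triethylsilyl peroxide F1 as both C13 epimers. Bu4NF (1 equiv, THF, 0 °C) then frees the peroxide anion, which closes ring C on the C16 mesylate with inversion to give 25 together with its C13 epimer, to be separated by chromatography. This gives up the stereocontrol at C13.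

2. Step 16. E2 elimination of the β-branched secondary mesylate, or base-induced Kornblum–DeLaMare cleavage of the newly formed secondary peroxide, may compete with the 6-exo-tet displacement. Fallback, setting out from 18 and returning at 23: triflation (Tf2O, 2,6-lutidine, CH2Cl2, −40 °C) gives the secondary triflate F2, which is displaced with inversion by 2-methoxyprop-2-yl hydroperoxide and CsOH in DMF at low temperature to give the peroxyketal-protected C16 hydroperoxide F3. Coupling of F3 with 9 under the conditions of step 14 gives the methylidene compound F4, and ozonolysis with Me2S work-up gives the C13 ketone F5. PPTS in methanol then removes the 2-methoxyprop-2-yl group; the freed hydroperoxide adds to the C13 ketone and the peroxyhemiketal is converted to the methyl ketal 23. Ring C is thus closed by ketalisation instead of by substitution.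

3. Step 6. The ylide may act as a base and isomerise the epoxide to an allylic alcohol by removing H-8, or attack at the neopentyl-like C11 may be too slow. Fallback, setting out from 6 and returning at 8: hydroboration–oxidation (BH3·THF; NaOH, H2O2) gives the primary alcohol F6, and Dess–Martin oxidation gives the aldehyde F7. Enolisation with KN(SiMe3)2 at −78 °C and hydroxylation with 2-(phenylsulfonyl)-3-phenyloxaziridine from the unhindered α-face gives the 9α-hydroxy aldehyde F8 (the configuration of C9 in F6 and F7 is irrelevant because the enolate is planar). Wittig methylenation with Ph3P=CH2 then gives 8.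

Further compounds
F1 | step 17 | C13 triethylsilyl peroxide of the C16 mesylate (both C13 epimers) | CC1(C)CCC[C@@]2(C)[C@H]1CC[C@@H](C)[C@]2(O[Si](C)(C)C)CCC(C)(OO[Si](CC)(CC)CC)CC[C@@H](OS(C)(=O)=O)[C@H](C)CO[Si](C)(C)C(C)(C)C
F2 | step 16 | (2R,3R)-6-bromo-1-(tert-butyldimethylsilyloxy)-2-methylhept-6-en-3-yl trifluoromethanesulfonate | C=C(Br)CC[C@@H](OS(=O)(=O)C(F)(F)F)[C@H](C)CO[Si](C)(C)C(C)(C)C
F3 | step 16 | (16S)-2-methoxyprop-2-yl peroxide of the bromoalkene | C=C(Br)CC[C@H](OOC(C)(C)OC)[C@H](C)CO[Si](C)(C)C(C)(C)C
F4 | step 16 | C13-methylidene coupling product carrying the C16 2-methoxyprop-2-yl peroxide | CC1(C)CCC[C@@]2(C)[C@H]1CC[C@@H](C)[C@]2(O[Si](C)(C)C)CCC(=C)CC[C@H](OOC(C)(C)OC)[C@H](C)CO[Si](C)(C)C(C)(C)C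
F5 | step 16 | C13 ketone carrying the C16 2-methoxyprop-2-yl peroxide | CC1(C)CCC[C@@]2(C)[C@H]1CC[C@@H](C)[C@]2(O[Si](C)(C)C)CCC(=O)CC[C@H](OOC(C)(C)OC)[C@H](C)CO[Si](C)(C)C(C)(C)C
F6 | step 6 | (8βH)-driman-11-ol (9α-H) | CC1(C)CCC[C@@]2(C)[C@H]1CC[C@@H](C)[C@@H]2CO
F7 | step 6 | (8βH)-driman-11-al (9α-H) | CC1(C)CCC[C@@]2(C)[C@H]1CC[C@@H](C)[C@@H]2C=O
F8 | step 6 | 9α-hydroxy-(8βH)-driman-11-al | CC1(C)CCC[C@@]2(C)[C@H]1CC[C@@H](C)[C@]2(O)C=O
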